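The quinone ring (C1–C4, C4a, C8a) of the 2-hydroxy-3-alkyl-1,4-naphthoquinone is opened at its C2(OH)=C3(alkyl) bond. The route exploits the 1,3-dicarbonyl relationship of C4=O and the enolic C2–OH: C2 is an ester carbonyl, C3 the α-carbon of an aryl ketone, and the unsubstituted benzo ring is benzyne. The precursor is the acyclic β-keto ester 8, already carrying the complete ester side chain. In one flask benzyne inserts into the CH2–C(=O) bond of 8, a methoxide-induced Claisen condensation closes the quinone ring at C2–C3, and air oxidises C1 (formerly the β-keto ester CH2), giving the target without protecting groups. The stereocentre comes from (S)-linalool.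

Key step: step 6

Assumption: (S)-(+)-linalool of high enantiomeric purity and methyl 4,4-dimethyl-5-oxopentanoate (otherwise the Michael adduct of isobutyraldehyde and methyl acrylate) are taken as purchasable.

Step 1
Reactants: 1 (S)-(+)-linalool, (3S)-3,7-dimethylocta-1,6-dien-3-ol
Product: 2 (2E,6S)-6-hydroxy-2,6-dimethylocta-2,7-dienal
Conditions: SeO2 (1.2 equiv), 1,4-dioxane, 80 °C
Reagents that add atoms: selenium dioxide, O=[Se]=O
Why: Riley allylic oxidation should work because SeO2 engages the electron-rich trisubstituted alkene in an ene reaction and [2,3]-sigmatropic shift that oxygenates the (E)-methyl group and then takes the allylic alcohol on to the (E)-enal, while the vinyl group has no allylic hydrogen and the (S)-carbinol centre bought with 1 is not touched.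

Step 2
Reactants: 2 (2E,6S)-6-hydroxy-2,6-dimethylocta-2,7-dienal
Product: 3 (2E,6S)-6-hydroxy-2,6-dimethylocta-2,7-dienoic acid
Conditions: NaClO2, NaH2PO4, 2-methyl-2-butene, t-BuOH/H2O, 0 → 23 °C
Reagents that add atoms: sodium chlorite, [Na+].[O-]Cl=O
Why: Pinnick oxidation should convert the enal into the acid through the chlorous acid adduct, while 2-methyl-2-butene traps the hypochlorous acid so that the vinyl group, the (E)-alkene and the tertiary alcohol stay intact.

Step 3
Reactants: 4 methyl 4,4-dimethyl-5-oxopentanoate
Product: 6 5,5-dimethyloxan-2-one (5,5-dimethyl-δ-valerolactone), via hydroxy ester 5 (not isolated)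
Conditions: NaBH4, MeOH, 0 °C; aq. HCl work-up; then TsOH·H2O (cat.), toluene, 80 °C
Reagents that add atoms: none
Why: NaBH4 should reduce the aldehyde chemoselectively in the presence of the methyl ester, and the resulting hydroxy ester should lactonise under acid with loss of methanol, helped by the gem-dimethyl effect.

Step 4
Reactants: 6 5,5-dimethyloxan-2-one
Product: 7 methyl 7-hydroxy-6,6-dimethyl-3-oxoheptanoate (in equilibrium with its six-membered lactol)
Conditions: MeOAc and LiN(i-Pr)2 (2.2 equiv each), THF, −78 °C; then 6, −78 → −40 °C; AcOH quench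
Reagents that add atoms: methyl acetate, CC(=O)OC
Why: In this crossed Claisen condensation the lithium enolate of methyl acetate should add to the lactone carbonyl, and the ring-opened β-keto ester is deprotonated by the second equivalent of enolate, which should prevent a second addition.

Step 5
Reactants: 3 (2E,6S)-6-hydroxy-2,6-dimethylocta-2,7-dienoic acid; 7 methyl 7-hydroxy-6,6-dimethyl-3-oxoheptanoate
Product: 8 methyl 7-{[(2E,6S)-6-hydroxy-2,6-dimethylocta-2,7-dienoyl]oxy}-6,6-dimethyl-3-oxoheptanoate
Conditions: EDC·HCl, DMAP, CH2Cl2, 0 → 23 °C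
Reagents that add atoms: none
Why: Steglich esterification should acylate the primary neopentyl hydroxyl of open-chain 7 (the lactol equilibrates to it) through the acyl-pyridinium of 3, while the tertiary allylic alcohol of 3 is too hindered to compete and the (E)-geometry is kept under these mild conditions.

Step 6
Reactants: 8 methyl 7-{[(2E,6S)-6-hydroxy-2,6-dimethylocta-2,7-dienoyl]oxy}-6,6-dimethyl-3-oxoheptanoate; 9 2-(trimethylsilyl)phenyl trifluoromethanesulfonate
Product: 13 3-(3-hydroxy-1,4-dioxo-1,4-dihydronaphthalen-2-yl)-2,2-dimethylpropyl (2E,6S)-6-hydroxy-2,6-dimethylocta-2,7-dienoate (target CNP0111177.1), via benzyne 10 (not isolated), via aryl ketone ester 11 (not isolated), via naphthalene-1,3-diol 12 (not isolated)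
Conditions: 9 (1.25 equiv), CsF (2.5 equiv), MeCN, 80 °C; then NaOMe (3 equiv), MeOH, 0 → 23 °C under argon, then air; AcOH quench
Reagents that add atoms: dioxygen (air), O=O
Why: Fluoride turns 9 into benzyne 10, the cesium enolate of 8 adds to it, and the aryl anion closes onto the ketone (transient four-membered benzocyclobutenoxide, 4-exo-trig) and fragments, so that the arene is inserted into the CH2–C(=O) bond and 11 results (aryne acyl-alkylation). Methoxide then generates the aryl ketone enolate of 11, whose α-carbon attacks the neighbouring methyl ester in a 6-(enolexo)-exo-trig Claisen (Dieckmann-type) condensation that forms the C2–C3 bond of the quinone ring, and loss of methoxide plus enolisation gives naphthalene-1,3-diol 12. Air oxidises the electron-rich naphtholate of 12 at its free ring position (C1 of the quinone) through a hydroperoxide that loses water, giving the 2-hydroxy-1,4-naphthoquinone. The closest known reaction type is the one-pot aryne acyl-alkylation, condensation and autoxidation of β-keto esters to 3-alkyl-2-hydroxy-1,4-naphthoquinones. No stereocentre is formed, and the remote (S)-carbinol centre and the (E)-enoate are not involved. The step needs chemoselectivity, which rests on the doubly stabilised enolate being by far the best partner for the symmetrical aryne (the tertiary alcohol is hindered), on the ketone enolate reaching the unhindered methyl arylacetate through an aromatisation-driven six-membered closure (the benzylic ester enolate could only close a four-membered ring), and on the neopentyl α-methyl enoate being hindered and conjugated toward methoxide in a short, cold base stage.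

Compound list
1 | (S)-(+)-linalool, (3S)-3,7-dimethylocta-1,6-dien-3-ol | C=C[C@@](C)(O)CCC=C(C)C | starting material
2 | (2E,6S)-6-hydroxy-2,6-dimethylocta-2,7-dienal | C=C[C@@](C)(O)CC/C=C(\C)C=O | intermediate
3 | (2E,6S)-6-hydroxy-2,6-dimethylocta-2,7-dienoic acid | C=C[C@@](C)(O)CC/C=C(\C)C(=O)O | intermediate
4 | methyl 4,4-dimethyl-5-oxopentanoate | COC(=O)CCC(C)(C)C=O | starting material
5 | methyl 5-hydroxy-4,4-dimethylpentanoate | COC(=O)CCC(C)(C)CO | intermediate (not isolated)
6 | 5,5-dimethyloxan-2-one | O=C1CCC(C)(C)CO1 | intermediate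
7 | methyl 7-hydroxy-6,6-dimethyl-3-oxoheptanoate | COC(=O)CC(=O)CCC(C)(C)CO | intermediate
8 | methyl 7-{[(2E,6S)-6-hydroxy-2,6-dimethylocta-2,7-dienoyl]oxy}-6,6-dimethyl-3-oxoheptanoate | C=C[C@@](C)(O)CC/C=C(\C)C(=O)OCC(C)(C)CCC(=O)CC(=O)OC | intermediate
9 | 2-(trimethylsilyl)phenyl trifluoromethanesulfonate | C[Si](C)(C)c1ccccc1OS(=O)(=O)C(F)(F)F | starting material
10 | benzyne (1,2-didehydrobenzene) | C1#CC=CC=C1 | intermediate (not isolated)
11 | methyl 2-[2-(5-{[(2E,6S)-6-hydroxy-2,6-dimethylocta-2,7-dienoyl]oxy}-4,4-dimethylpentanoyl)phenyl]acetate | C=C[C@@](C)(O)CC/C=C(\C)C(=O)OCC(C)(C)CCC(=O)c1ccccc1CC(=O)OC | intermediate (not isolated)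
12 | 3-(1,3-dihydroxynaphthalen-2-yl)-2,2-dimethylpropyl (2E,6S)-6-hydroxy-2,6-dimethylocta-2,7-dienoate | C=C[C@@](C)(O)CC/C=C(\C)C(=O)OCC(C)(C)Cc1c(O)cc2ccccc2c1O | intermediate (not isolated)
13 | 3-(3-hydroxy-1,4-dioxo-1,4-dihydronaphthalen-2-yl)-2,2-dimethylpropyl (2E,6S)-6-hydroxy-2,6-dimethylocta-2,7-dienoate | C=C[C@@](C)(O)CC/C=C(\C)C(=O)OCC(C)(C)CC1=C(O)C(=O)c2ccccc2C1=O | target

Total step count: 6
Longest linear sequence: 4 steps (1 → 2 → 3 → 8 → 13, or 4 → 6 → 7 → 8 → 13)

Steps most likely to fail

Step 6. During the base stage methoxide may cleave the side-chain ester or let the tertiary alkoxide add to the enoate (oxa-Michael cyclisation), and the aryne may arylate the tertiary hydroxyl. The fallback sets out from 7 and builds the quinone before the acid is attached. Silylation of 7 (t-BuPh2SiCl, imidazole, DMF) should give methyl 7-[(tert-butyldiphenylsilyl)oxy]-6,6-dimethyl-3-oxoheptanoate F1. The same aryne, Claisen and air sequence with 9 should pass through methyl 2-(2-{5-[(tert-butyldiphenylsilyl)oxy]-4,4-dimethylpentanoyl}phenyl)acetate F2 and 2-{3-[(tert-butyldiphenylsilyl)oxy]-2,2-dimethylpropyl}naphthalene-1,3-diol F3, neither isolated, to 3-{3-[(tert-butyldiphenylsilyl)oxy]-2,2-dimethylpropyl}-2-hydroxynaphthalene-1,4-dione F4. HF·pyridine in MeCN should then free 2-hydroxy-3-(3-hydroxy-2,2-dimethylpropyl)naphthalene-1,4-dione F5. Its primary hydroxyl is esterified with acid 3 (EDC·HCl, DMAP, CH2Cl2); any O-acylated quinone hydroxyl is a vinylogous anhydride and should be hydrolysed in the aqueous NaHCO3 work-up. This comes back to the route at 13.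

Step 5. Acylation may be slow because the hydroxy ketone sits partly as its lactol, and the lactol may dehydrate to the cyclic enol ether or the β-keto ester enol may be acylated instead. The fallback sets out from 6 and 3 and installs the β-keto ester after the ester bond. Opening of 6 with MeNH(OMe)·HCl and AlMe3 in CH2Cl2 should give 5-hydroxy-N-methoxy-N,4,4-trimethylpentanamide F6, a hydroxy amide that cannot form a lactol. Steglich esterification with 3 should give 5-[methoxy(methyl)amino]-2,2-dimethyl-5-oxopentyl (2E,6S)-6-hydroxy-2,6-dimethylocta-2,7-dienoate F7. The lithium enolate of methyl acetate (3 equiv, THF, −78 °C) should then add to the N-methoxy-N-methyl amide (Weinreb ketone synthesis) in preference to the hindered conjugated ester, coming back to the route at 8.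

Step 1. The hot, acidic selenium medium may cause allylic transposition or dehydration of the tertiary allylic alcohol, and oxidation may stall at the allylic alcohol. The fallback sets out from 1 and replaces C–H oxidation by cleavage and olefination. Ozonolysis limited to one equivalent (O3, CH2Cl2/MeOH, −78 °C; Me2S) should cleave the electron-rich trisubstituted alkene in preference to the vinyl group and give (5S)-5-ethenyl-5-methyloxolan-2-ol F8, the lactol of (4S)-4-hydroxy-4-methylhex-5-enal. Wittig reaction of F8 with the stabilised ylide 2-(triphenylphosphoranylidene)propanal (toluene, 90 °C) should give the (E)-enal, coming back to the route at 2.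

Further compounds
F1 | step 6 | methyl 7-[(tert-butyldiphenylsilyl)oxy]-6,6-dimethyl-3-oxoheptanoate | COC(=O)CC(=O)CCC(C)(C)CO[Si](c1ccccc1)(c1ccccc1)C(C)(C)C
F2 | step 6 | methyl 2-(2-{5-[(tert-butyldiphenylsilyl)oxy]-4,4-dimethylpentanoyl}phenyl)acetate | COC(=O)Cc1ccccc1C(=O)CCC(C)(C)CO[Si](c1ccccc1)(c1ccccc1)C(C)(C)C
F3 | step 6 | 2-{3-[(tert-butyldiphenylsilyl)oxy]-2,2-dimethylpropyl}naphthalene-1,3-diol | CC(C)(CO[Si](c1ccccc1)(c1ccccc1)C(C)(C)C)Cc1c(O)cc2ccccc2c1O
F4 | step 6 | 3-{3-[(tert-butyldiphenylsilyl)oxy]-2,2-dimethylpropyl}-2-hydroxynaphthalene-1,4-dione | CC(C)(CO[Si](c1ccccc1)(c1ccccc1)C(C)(C)C)CC1=C(O)C(=O)c2ccccc2C1=O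
F5 | step 6 | 2-hydroxy-3-(3-hydroxy-2,2-dimethylpropyl)naphthalene-1,4-dione | CC(C)(CO)CC1=C(O)C(=O)c2ccccc2C1=O
F6 | step 5 | 5-hydroxy-N-methoxy-N,4,4-trimethylpentanamide | CON(C)C(=O)CCC(C)(C)CO
F7 | step 5 | 5-[methoxy(methyl)amino]-2,2-dimethyl-5-oxopentyl (2E,6S)-6-hydroxy-2,6-dimethylocta-2,7-dienoate | C=C[C@@](C)(O)CC/C=C(\C)C(=O)OCC(C)(C)CCC(=O)N(C)OC
F8 | step 1 | (5S)-5-ethenyl-5-methyloxolan-2-ol (anomer mixture) | C=C[C@@](C)(O1)CCC1O
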